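**Retrosynthetic overview**

1. Presumed biosynthesis: a guai-4-en-12,8-olide carrying 11-OH is epoxidised on the α face of C4=C5, the 11-OH opens the epoxide at C5 to give the oxolane, and the lactone arises by acylation of O8 by C12. The route closes both heterocycles in this way.
2. Last bond: angelate on the 2α-OH. Before it: oxolane by 2α-OH-directed epoxidation and 5-exo epoxide opening; before that: lactone by hydride delivery to C8 and O8→C12 acylation.
3. Seven-membered ring: ring-closing metathesis (C9=C10), then cuprate methylation (C14).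
4. Five-membered ring from a (4S)-silyloxycyclopentenone: vinyl cuprate at C1, methylenation at C5, Michael addition of a pyruvate-aldol thioester (C7, C11–C13) with enol-triflate trapping, Stille methylation (C15).
5. Ring order: cyclopentene (bought) → cycloheptene → γ-lactone → oxolane.

Assumption: guaiane numbering (C1–C5 five-membered ring; C5–C10 and C1 seven-membered ring; C11–C13 on C7; C14 on C10; C15 on C4) and the α/β descriptors of the target (C7 side chain β) are used for all intermediates. Ring closure by metathesis rather than by transannular cyclization of a ten-membered ring is a deliberate choice.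

**Route**

Step 1
Reactants: 1 S-ethyl ethanethioate; 2 chlorotrimethylsilane
Product: 3 1-(ethylsulfanyl)-1-(trimethylsilyloxy)ethene
Conditions: LDA, THF, −78 °C; then Me3SiCl
Reagents that add atoms: chlorotrimethylsilane (2), C[Si](C)(C)Cl
Why: Kinetic enolisation of the thioester and O-silylation give the silyl ketene thioacetal for a Mukaiyama aldol; no stereocenter is formed.

Step 2
Reactants: 3 1-(ethylsulfanyl)-1-(trimethylsilyloxy)ethene; 4 methyl pyruvate
Product: 6 methyl (2S)-4-(ethylsulfanyl)-2-hydroxy-2-methyl-4-oxobutanoate, via silyl ether 5 (not isolated)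
Conditions: Cu(OTf)2 (10 mol%), (S,S)-t-Bu-box (11 mol%), THF, −78 °C; then 1 M HCl
Reagents that add atoms: methyl pyruvate (4), CC(=O)C(=O)OC
Why: Catalytic enantioselective Mukaiyama aldol (Evans type) in which the bis(oxazoline)–Cu(OTf)2 chelate of the pyruvate exposes one ketone face, so the (S)-carbinol (C11) is set by the ligand; acid then cleaves the silyl ether.

Step 3
Reactants: 7 (4S)-4-(tert-butyldimethylsilyloxy)cyclopent-2-en-1-one; 8 vinylmagnesium bromide; 9 N,N-dimethylmethyleneiminium iodide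
Product: 13 (3S,4S)-4-(tert-butyldimethylsilyloxy)-2-methylidene-3-vinylcyclopentan-1-one, via magnesium enolate 10 (not isolated), via Mannich base 11 (not isolated), via methiodide 12 (not isolated)
Conditions: CuBr·SMe2 (5 mol%), THF, −78 °C; CH2=NMe2 iodide, −78 to 0 °C; MeI; DBU, rt
Reagents that add atoms: vinylmagnesium bromide (8), C=C[Mg]Br; N,N-dimethylmethyleneiminium iodide (9), C=[N+](C)C.[I-]
Why: Copper-catalysed conjugate addition puts the vinyl group anti to the silyloxy group and so sets C1 (1α-H); the enolate is trapped in a Mannich reaction and the amine is expelled after N-methylation (Hofmann-type elimination) to give the exocyclic enone.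

Step 4
Reactants: 13 (3S,4S)-4-(tert-butyldimethylsilyloxy)-2-methylidene-3-vinylcyclopentan-1-one; 6 methyl (2S)-4-(ethylsulfanyl)-2-hydroxy-2-methyl-4-oxobutanoate; 14 N-phenylbis(trifluoromethanesulfonimide)
Product: 16 methyl (2S,3R)-4-[(4S,5S)-4-(tert-butyldimethylsilyloxy)-2-(trifluoromethanesulfonyloxy)-5-vinylcyclopent-1-en-1-yl]-3-(ethylsulfanylcarbonyl)-2-hydroxy-2-methylbutanoate, via dilithium enolate 15 (not isolated)
Conditions: 6, LDA (2.1 equiv), THF, −78 °C; 13; then PhNTf2, −78 to 0 °C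
Reagents that add atoms: N-phenylbis(trifluoromethanesulfonimide) (14), O=S(=O)(N(c1ccccc1)S(=O)(=O)C(F)(F)F)C(F)(F)F
Why: Michael addition of the chelated dilithio β-alkoxy thioester enolate (Fráter–Seebach-type dianion) to the exo-methylene ketone forms C6–C7 with C6 anti to O11 along the extended C8–C7–C11–C12 chain (7R), and the regiodefined C4 enolate is trapped as the enol triflate.

Step 5
Reactants: 16 enol triflate (name as in step 4); 17 tetramethylstannane
Product: 18 methyl (2S,3R)-4-[(4S,5S)-4-(tert-butyldimethylsilyloxy)-2-methyl-5-vinylcyclopent-1-en-1-yl]-3-(ethylsulfanylcarbonyl)-2-hydroxy-2-methylbutanoate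
Conditions: Me4Sn, Pd(PPh3)4 (5 mol%), LiCl, DMF, 80 °C
Reagents that add atoms: tetramethylstannane (17), C[Sn](C)(C)C
Why: Stille coupling of the enol triflate installs C15 on the tetrasubstituted C4=C5 alkene, and the thioester is inert without a copper cofactor; no stereocenter is formed.

Step 6
Reactants: 18 methyl alkene thioester (name as in step 5); 19 tributyl(vinyl)stannane
Product: 20 methyl (2S,3R)-3-{[(4S,5S)-4-(tert-butyldimethylsilyloxy)-2-methyl-5-vinylcyclopent-1-en-1-yl]methyl}-2-hydroxy-2-methyl-4-oxohex-5-enoate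
Conditions: Pd2(dba)3 (2.5 mol%), P(2-furyl)3, CuOP(O)Ph2 (1.5 equiv), THF, 50 °C
Reagents that add atoms: tributyl(vinyl)stannane (19), C=C[Sn](CCCC)(CCCC)CCCC
Why: Liebeskind–Srogl-type Pd/Cu coupling of the thioester with the vinylstannane gives the vinyl ketone under neutral conditions that leave the enolisable C7 centre and the free tertiary alcohol untouched.

Step 7
Reactants: 20 vinyl ketone (name as in step 6)
Product: 21 methyl (11S)-2α-(tert-butyldimethylsilyloxy)-11-hydroxy-8-oxo-14-nor-1αH,7αH-guaia-4,9-dien-12-oate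
Conditions: second-generation Grubbs catalyst (5 mol%), CH2Cl2, 40 °C
Reagents that add atoms: none
Why: Ring-closing metathesis between the C1 vinyl group and the vinyl ketone closes the seven-membered ring as the cis-enone while the tetrasubstituted C4=C5 alkene stays inert; no stereocenter is formed.

Step 8
Reactants: 21 bicyclic enone (name as in step 7); 22 lithium dimethylcuprate
Product: 23 methyl (11S)-2α-(tert-butyldimethylsilyloxy)-11-hydroxy-8-oxo-1αH,7αH,10βH-guai-4-en-12-oate
Conditions: Me2CuLi (2.5 equiv), Et2O, −78 °C; then H2O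
Reagents that add atoms: lithium dimethylcuprate (22), [Li+].C[Cu-]C
Why: Conjugate addition of the Gilman cuprate occurs trans to the substituent on the neighbouring ring-fusion carbon (the C1–C2 bond on the β face), so C14 enters on the α face and C10 is set (10β-H).

Step 9
Reactants: 23 methyl ketone (name as in step 8)
Product: 26 2α,11-dihydroxy-1αH,7αH,10βH-guai-4-en-12,8β-olide, via lithium alkoxide 24 (not isolated), via silyl lactone 25 (not isolated)
Conditions: LiBH(s-Bu)3, THF, −78 to 0 °C; then Bu4NF, 0 °C to rt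
Reagents that add atoms: none
Why: The bulky hydride attacks the C8 ketone from the face opposite the C7 side chain, and the resulting 8β-alkoxide (cis to C11) acylates itself with the C12 ester (lactonisation, the biosynthetic O8 acylation); fluoride then removes the silyl group.

Step 10
Reactants: 26 2α,11-dihydroxy-1αH,7αH,10βH-guai-4-en-12,8β-olide; 27 tert-butyl hydroperoxide
Product: 29 2α,4α-dihydroxy-5β,11-epoxy-1αH,7αH,10βH-guaian-12,8β-olide, via epoxide 28 (not isolated)
Conditions: VO(acac)2 (5 mol%), t-BuOOH, CH2Cl2, 0 °C to rt; then CSA (10 mol%)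
Reagents that add atoms: tert-butyl hydroperoxide (27), CC(C)(C)OO
Why: Vanadium-catalysed hydroxyl-directed epoxidation delivers oxygen to the face of the homoallylic 2α-OH (4α,5α-epoxide), and the 11-OH opens it at C5 in a 5-exo anti fashion, which is the presumed biosynthetic oxolane closure and sets 4α-OH and 5β-O.

Step 11
Reactants: 29 2α,4α-dihydroxy-5β,11-epoxy-1αH,7αH,10βH-guaian-12,8β-olide; 30 angelic acid; 31 2,4,6-trichlorobenzoyl chloride
Product: 33 2α-angeloyloxy-4α-hydroxy-5β,11-epoxy-1αH,7αH,10βH-guaian-12,8β-olide (CNP0293659.1), via mixed anhydride 32 (not isolated)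
Conditions: 30, 2,4,6-Cl3C6H2COCl, Et3N, toluene, rt; then 29, 80 °C
Reagents that add atoms: angelic acid (30), C/C=C(/C)C(=O)O
Why: Yamaguchi mixed-anhydride esterification without DMAP acylates the secondary 2α-OH in preference to the tertiary 4-OH and keeps the Z geometry of the angelate; C2 retains its configuration.

**Compound list**

1 | S-ethyl ethanethioate | CC(=O)SCC | starting material
2 | chlorotrimethylsilane | C[Si](C)(C)Cl | starting material
3 | 1-(ethylsulfanyl)-1-(trimethylsilyloxy)ethene | C=C(O[Si](C)(C)C)SCC | intermediate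
4 | methyl pyruvate | CC(=O)C(=O)OC | starting material
5 | methyl (2S)-4-(ethylsulfanyl)-2-methyl-4-oxo-2-(trimethylsilyloxy)butanoate | COC(=O)[C@@](C)(O[Si](C)(C)C)CC(=O)SCC | intermediate
6 | methyl (2S)-4-(ethylsulfanyl)-2-hydroxy-2-methyl-4-oxobutanoate | COC(=O)[C@@](C)(O)CC(=O)SCC | intermediate
7 | (4S)-4-(tert-butyldimethylsilyloxy)cyclopent-2-en-1-one | O=C1C=C[C@@H](O[Si](C)(C)C(C)(C)C)C1 | starting material
8 | vinylmagnesium bromide | C=C[Mg]Br | starting material
9 | N,N-dimethylmethyleneiminium iodide (Eschenmoser's salt) | C=[N+](C)C.[I-] | starting material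
10 | bromomagnesium enolate of trans-4-(tert-butyldimethylsilyloxy)-3-vinylcyclopentanone (1αH, 2α-OTBS) | C=C[C@H]1C=C(O[Mg]Br)C[C@@H]1O[Si](C)(C)C(C)(C)C | intermediate
11 | all-trans 2-[(dimethylamino)methyl]-4-(tert-butyldimethylsilyloxy)-3-vinylcyclopentan-1-one | C=C[C@H]1[C@H](CN(C)C)C(=O)C[C@@H]1O[Si](C)(C)C(C)(C)C | intermediate
12 | N-methyl ammonium iodide of 11 | C=C[C@H]1[C@H](C[N+](C)(C)C)C(=O)C[C@@H]1O[Si](C)(C)C(C)(C)C.[I-] | intermediate
13 | (3S,4S)-4-(tert-butyldimethylsilyloxy)-2-methylidene-3-vinylcyclopentan-1-one | C=C[C@H]1C(=C)C(=O)C[C@@H]1O[Si](C)(C)C(C)(C)C | intermediate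
14 | N-phenylbis(trifluoromethanesulfonimide) | O=S(=O)(N(c1ccccc1)S(=O)(=O)C(F)(F)F)C(F)(F)F | starting material
15 | dilithium enolate/alkoxide of the Michael adduct | C=C[C@H]1C(C[C@@H](C(=O)SCC)[C@](C)(O[Li])C(=O)OC)=C(O[Li])C[C@@H]1O[Si](C)(C)C(C)(C)C | intermediate
16 | enol triflate (name in step 4) | C=C[C@H]1C(C[C@@H](C(=O)SCC)[C@](C)(O)C(=O)OC)=C(OS(=O)(=O)C(F)(F)F)C[C@@H]1O[Si](C)(C)C(C)(C)C | intermediate
17 | tetramethylstannane | C[Sn](C)(C)C | starting material
18 | methyl alkene thioester (name in step 5) | C=C[C@H]1C(C[C@@H](C(=O)SCC)[C@](C)(O)C(=O)OC)=C(C)C[C@@H]1O[Si](C)(C)C(C)(C)C | intermediate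
19 | tributyl(vinyl)stannane | C=C[Sn](CCCC)(CCCC)CCCC | starting material
20 | vinyl ketone (name in step 6) | C=C[C@H]1C(C[C@@H](C(=O)C=C)[C@](C)(O)C(=O)OC)=C(C)C[C@@H]1O[Si](C)(C)C(C)(C)C | intermediate
21 | methyl (11S)-2α-(tert-butyldimethylsilyloxy)-11-hydroxy-8-oxo-14-nor-1αH,7αH-guaia-4,9-dien-12-oate | O=C1C=C[C@H]2C(C[C@@H]1[C@](C)(O)C(=O)OC)=C(C)C[C@@H]2O[Si](C)(C)C(C)(C)C | intermediate
22 | lithium dimethylcuprate | [Li+].C[Cu-]C | starting material
23 | methyl (11S)-2α-(tert-butyldimethylsilyloxy)-11-hydroxy-8-oxo-1αH,7αH,10βH-guai-4-en-12-oate | O=C1C[C@@H](C)[C@H]2C(C[C@@H]1[C@](C)(O)C(=O)OC)=C(C)C[C@@H]2O[Si](C)(C)C(C)(C)C | intermediate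
24 | lithium 8β-alkoxide of the 8β-hydroxy ester from 23 | [Li]O[C@@H]1C[C@@H](C)[C@H]2C(C[C@@H]1[C@](C)(O)C(=O)OC)=C(C)C[C@@H]2O[Si](C)(C)C(C)(C)C | intermediate
25 | 2α-(tert-butyldimethylsilyloxy)-11-hydroxy-1αH,7αH,10βH-guai-4-en-12,8β-olide | C[C@@H]1C[C@H]2OC(=O)[C@@](C)(O)[C@H]2CC3=C(C)C[C@H](O[Si](C)(C)C(C)(C)C)[C@@H]13 | intermediate
26 | 2α,11-dihydroxy-1αH,7αH,10βH-guai-4-en-12,8β-olide | C[C@@H]1C[C@H]2OC(=O)[C@@](C)(O)[C@H]2CC3=C(C)C[C@H](O)[C@@H]13 | intermediate
27 | tert-butyl hydroperoxide | CC(C)(C)OO | starting material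
28 | 4α,5α-epoxy-2α,11-dihydroxy-1αH,7αH,10βH-guaian-12,8β-olide | C[C@@H]1C[C@H]2OC(=O)[C@@](C)(O)[C@H]2C[C@@]34O[C@]3(C)C[C@H](O)[C@@H]14 | intermediate
29 | 2α,4α-dihydroxy-5β,11-epoxy-1αH,7αH,10βH-guaian-12,8β-olide | O[C@H]1C[C@@](C)(O)[C@@]23C[C@H]4[C@@H](C[C@@H](C)[C@H]12)OC(=O)[C@@]4(C)O3 | intermediate
30 | angelic acid, (Z)-2-methylbut-2-enoic acid | C/C=C(/C)C(=O)O | starting material
31 | 2,4,6-trichlorobenzoyl chloride | O=C(Cl)c1c(Cl)cc(Cl)cc1Cl | starting material
32 | angelic 2,4,6-trichlorobenzoic anhydride | C/C=C(/C)C(=O)OC(=O)c1c(Cl)cc(Cl)cc1Cl | intermediate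
33 | 2α-angeloyloxy-4α-hydroxy-5β,11-epoxy-1αH,7αH,10βH-guaian-12,8β-olide (CNP0293659.1) | C/C=C(/C)C(=O)O[C@H]1C[C@@](C)(O)[C@@]23C[C@H]4[C@@H](C[C@@H](C)[C@H]12)OC(=O)[C@@]4(C)O3 | target

**Step count and risks**

Total steps: 11. Longest linear sequence: 10 (steps 1, 2, 4–11).

Most likely to fail:

- **Step 4** (diastereoselectivity at C7 when the carbinol carbon carries Me and CO2Me, and survival of the dianion/triflation sequence).
- **Step 9** (the hydride may give the 8α-alcohol, which cannot form the cis-lactone). The fallback sets out from 23. NaBH4 in MeOH gives the trans 8α-hydroxy ester F1, and LiOH gives the hydroxy acid F2. Mitsunobu lactonisation (PPh3, DIAD) then forms the O8–C12 bond with inversion at C8 and comes back to the route at 25, which is desilylated as in step 9.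
- **Step 10** (the tertiary 11-OH may direct the epoxidation to the β face, from which the epoxide cannot be opened at C5 with inversion). The fallback sets out from 26. NBS in CH2Cl2 forms bromonium ions reversibly on both faces, and only the α-bromonium ion can be opened at C5 by the β-oriented 11-OH, which gives the 4α-bromo oxolane F3. Radical oxygenation (Bu3SnH, O2) replaces bromine by hydroxyl from the less hindered α face and comes back to the route at 29.

**Further compounds**

F1 | step 9 | methyl (11S)-2α-(tert-butyldimethylsilyloxy)-8α,11-dihydroxy-1αH,7αH,10βH-guai-4-en-12-oate | O[C@H]1C[C@@H](C)[C@H]2C(C[C@@H]1[C@](C)(O)C(=O)OC)=C(C)C[C@@H]2O[Si](C)(C)C(C)(C)C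
F2 | step 9 | (11S)-2α-(tert-butyldimethylsilyloxy)-8α,11-dihydroxy-1αH,7αH,10βH-guai-4-en-12-oic acid | O[C@H]1C[C@@H](C)[C@H]2C(C[C@@H]1[C@](C)(O)C(=O)O)=C(C)C[C@@H]2O[Si](C)(C)C(C)(C)C
F3 | step 10 | 4α-bromo-2α-hydroxy-5β,11-epoxy-1αH,7αH,10βH-guaian-12,8β-olide | O[C@H]1C[C@@](C)(Br)[C@@]23C[C@H]4[C@@H](C[C@@H](C)[C@H]12)OC(=O)[C@@]4(C)O3
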